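**Strategy.** The butenolide is cut between its α-carbon C11 and the lactone carbonyl C12 (germacrane numbering; C13 is the acetoxymethyl carbon, C6/C7 the fusion to the ten-membered ring). C11 carries C12, C7 and the oxygenated C13, the pattern left by acylmetalation at the central carbon of an allene. The precursor is therefore a ten-membered α-allenol: C6–OH beside an exocyclic vinylidene C7=C11=C13H2, made by chromium-mediated closure of a propargylic bromide onto an enal. One palladium-catalysed oxidative carbonylation should then bring in C12 as CO, close the butenolide ring by C11–C12 bond formation, fix the tetrasubstituted C7=C11 olefin and place the acetate on C13. Epoxidation of C1=C10 ends the route.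

Key step: step 11

Remark (assumption): compound 1, the C5 acetal-aldehyde of industrial carotenoid manufacture, is taken as purchasable; all ring compounds are kept at or below room temperature because 1(10),4-dienes of this ring size undergo Cope rearrangement on heating.

**Step 1**
Reactants: 1 (E)-4,4-dimethoxy-2-methylbut-2-enal
Product: 2 (2E,4S)-1,1-dimethoxy-3-methylhepta-2,6-dien-4-ol
Conditions: allylSnBu3, (S)-BINOL (20 mol%), Ti(OiPr)4 (10 mol%), 4 Å MS, CH2Cl2, −20 °C; aq. NaHCO3
Reagents that add atoms: allyltributylstannane, C=CC[Sn](CCCC)(CCCC)CCCC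
Why: Keck asymmetric allylation, in which the (S)-BINOL–titanium Lewis acid activates the enal carbonyl and the allylstannane adds 1,2 to its Si face, setting the S carbinol centre (C3 of the target) while the acetal and the E olefin are untouched.

**Step 2**
Reactants: 2 (2E,4S)-1,1-dimethoxy-3-methylhepta-2,6-dien-4-ol
Product: 3 (2E,4S)-4-(tert-butyldimethylsilyloxy)-1,1-dimethoxy-3-methylhepta-2,6-diene
Conditions: TBSCl, imidazole, DMF, rt
Reagents that add atoms: tert-butyldimethylsilyl chloride, CC(C)(C)[Si](C)(C)Cl
Why: Routine silylation of the secondary allylic alcohol, which shields C3–O through the bromination and organolithium steps and leaves the stereocentre untouched.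

**Step 3**
Reactants: 3 (2E,4S)-4-(tert-butyldimethylsilyloxy)-1,1-dimethoxy-3-methylhepta-2,6-diene; 4 methacrolein (2-methylprop-2-enal)
Product: 5 (2E,5S,6E)-5-(tert-butyldimethylsilyloxy)-8,8-dimethoxy-2,6-dimethylocta-2,6-dienal
Conditions: second-generation Grubbs catalyst (5 mol%), 4 (5 equiv), CH2Cl2, 40 °C
Reagents that add atoms: none
Why: Olefin cross-metathesis of a monosubstituted alkene with an α-substituted acrolein is known to give the conjugated trisubstituted enal as the E isomer (the later E C1=C10 bond), and the hindered C4=C5 bond does not take part.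

**Step 4**
Reactants: 5 (2E,5S,6E)-5-(tert-butyldimethylsilyloxy)-8,8-dimethoxy-2,6-dimethylocta-2,6-dienal
Product: 6 (2E,5S,6E)-5-(tert-butyldimethylsilyloxy)-8,8-dimethoxy-2,6-dimethylocta-2,6-dien-1-ol
Conditions: NaBH4, CeCl3·7H2O, MeOH, −20 °C
Reagents that add atoms: none
Why: Luche reduction delivers hydride 1,2 to the enal and gives the primary allylic alcohol without touching the acetal or the silyl ether.

**Step 5**
Reactants: 6 (2E,5S,6E)-5-(tert-butyldimethylsilyloxy)-8,8-dimethoxy-2,6-dimethylocta-2,6-dien-1-ol
Product: 7 (2E,4S,6E)-8-bromo-4-(tert-butyldimethylsilyloxy)-1,1-dimethoxy-3,7-dimethylocta-2,6-diene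
Conditions: CBr4, PPh3, 2,6-lutidine, CH2Cl2, 0 °C
Reagents that add atoms: carbon tetrabromide, BrC(Br)(Br)Br
Why: Appel reaction, in which bromide displaces the oxyphosphonium group by SN2 and gives the primary allylic bromide without allylic shift under cold, buffered conditions.

**Step 6**
Reactants: 7 (2E,4S,6E)-8-bromo-4-(tert-butyldimethylsilyloxy)-1,1-dimethoxy-3,7-dimethylocta-2,6-diene
Product: 9 (6E,9S,10E)-9-(tert-butyldimethylsilyloxy)-12,12-dimethoxy-6,10-dimethyldodeca-6,10-dien-2-yn-1-ol, via lithium acetylide 8 (not isolated)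
Conditions: propyne, n-BuLi (2 equiv per propyne), TMEDA, Et2O/hexane, −78 → 0 °C; 7, −78 °C → rt; then (CH2O)n, THF, rt
Reagents that add atoms: 1,3-dilithiopropyne, [Li]CC#C[Li] (from propyne, CC#C); formaldehyde (as paraformaldehyde), C=O
Why: Propargylation with 1,3-dilithiopropyne, which alkylates primary allylic bromides at its sp3 carbon by SN2 and leaves a lithium acetylide that formaldehyde hydroxymethylates in the same flask; no stereocentre is affected.

**Step 7**
Reactants: 9 (6E,9S,10E)-9-(tert-butyldimethylsilyloxy)-12,12-dimethoxy-6,10-dimethyldodeca-6,10-dien-2-yn-1-ol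
Product: 10 (2E,4S,6E)-12-bromo-4-(tert-butyldimethylsilyloxy)-1,1-dimethoxy-3,7-dimethyldodeca-2,6-dien-10-yne
Conditions: CBr4, PPh3, 2,6-lutidine, CH2Cl2, 0 °C
Reagents that add atoms: carbon tetrabromide, BrC(Br)(Br)Br
Why: Appel reaction on the primary propargylic alcohol gives the 1-bromo-2-alkyne that serves as the chromium-reactive terminus for ring closure.

**Step 8**
Reactants: 10 (2E,4S,6E)-12-bromo-4-(tert-butyldimethylsilyloxy)-1,1-dimethoxy-3,7-dimethyldodeca-2,6-dien-10-yne
Product: 12 (2E,4S,6E)-12-bromo-4-hydroxy-3,7-dimethyldodeca-2,6-dien-10-ynal, via silyl ether enal 11 (not isolated)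
Conditions: 48% aq. HF, MeCN, 0 °C → rt
Reagents that add atoms: water, O
Why: Dilute aqueous acid hydrolyses the dimethyl acetal to the E enal (the mild hydrolysis by which 4-hydroxy-2-enals are released from their acetals) and HF cleaves the secondary silyl ether, while the propargylic bromide and C3 are untouched.

**Step 9**
Reactants: 12 (2E,4S,6E)-12-bromo-4-hydroxy-3,7-dimethyldodeca-2,6-dien-10-ynal
Product: 13 (2E,4S,6E)-12-bromo-3,7-dimethyl-1-oxododeca-2,6-dien-10-yn-4-yl acetate
Conditions: Ac2O, Et3N, DMAP (5 mol%), CH2Cl2, −20 → 0 °C, short reaction time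
Reagents that add atoms: acetic anhydride, CC(=O)OC(C)=O
Why: DMAP-catalysed acylation installs the C3 acetate of the target, and the short, cold reaction keeps amine alkylation by the propargylic bromide negligible.

**Step 10**
Reactants: 13 (2E,4S,6E)-12-bromo-3,7-dimethyl-1-oxododeca-2,6-dien-10-yn-4-yl acetate
Product: 14 (1S,2E,4R,8E)-5-ethenylidene-4-hydroxy-2,8-dimethylcyclodeca-2,8-dien-1-yl acetate (germacrane numbering: 3S-acetoxy, 6R-hydroxy, E olefins C1=C10 and C4=C5, vinylidene C7=C11=C13H2)
Conditions: CrCl2 (6 equiv), chiral 1,8-bis(oxazolin-2-yl)carbazole ligand (6.5 equiv, the enantiomer that directs Si-face attack), iPr2NEt, THF, rt; 13 added by syringe pump (final 2 mM)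
Reagents that add atoms: none
Why: Nozaki–Hiyama–Kishi-type Barbier macrocyclisation, in which divalent chromium turns the propargylic bromide into a propargylchromium species that adds through its γ-carbon C7 (SE2′, the known course for 1-bromo-2-alkynes, which give α-allenic alcohols) to the aldehyde, and the chiral ligand on trivalent chromium directs C7 to the Si face of C6=O so that the new carbinol centre is 6R.

**Step 11**
Reactants: 14 (1S,2E,4R,8E)-5-ethenylidene-4-hydroxy-2,8-dimethylcyclodeca-2,8-dien-1-yl acetate
Product: 15 (3S,6R)-3,13-diacetoxygermacra-1(10)E,4E,7(11)-trien-12,6-olide (butenolide fused at C6–C7 to the ten-membered ring; C11 bears CH2OAc)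
Conditions: Pd(OAc)2 (10 mol%), p-benzoquinone (2 equiv), LiOAc (3 equiv), CO (1 atm), AcOH/THF 1:4, rt
Reagents that add atoms: carbon monoxide, [C-]#[O+]; acetic acid, CC(=O)O
Why: Proposed new method: Pd(OAc)2, CO and the C6 hydroxyl should give an alkoxycarbonylpalladium species (O–C12 bond), whose acyl carbon adds to the central allene carbon C11 by syn insertion of the distal C11=C13 π-bond, which lies in the plane of the C6 tether; this 5-exo-trig acylpalladation closes the butenolide ring by forming C11–C12 and leaves a 2-acyl π-allylpalladium unit over C7–C11–C13. Benzoquinone-assisted attack of acetate at the unhindered terminus C13 should then give the conjugated tetrasubstituted C7=C11 olefin with the C13 acetate in place, and benzoquinone/AcOH returns zerovalent palladium to divalent palladium. The closest known reaction type is the PdCl2/CuCl2 chlorocyclocarbonylation of 2,3-allenols to 3-(chloromethyl)butenolides, joined here with the known benzoquinone-mediated acetoxylation of π-allylpalladium intermediates generated from allenes and 1,3-dienes. No stereocentre is formed, and C6 keeps its configuration because its C–O bond is never broken. The step needs chemoselectivity for the allene over the two trisubstituted ring olefins and regioselectivity for C13 over C7: only the allene can reach the O-bound acylpalladium through a five-membered transition state, and attack at the primary carbon is sterically favoured and gives the conjugated product.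

**Step 12**
Reactants: 15 (3S,6R)-3,13-diacetoxygermacra-1(10)E,4E,7(11)-trien-12,6-olide
Product: 16 (1R,3S,6R,10R)-3,13-diacetoxy-1,10-epoxygermacra-4E,7(11)-dien-12,6-olide (target, CNP0294733.1)
Conditions: mCPBA (1.05 equiv), NaHCO3, CH2Cl2, −20 → 0 °C
Reagents that add atoms: meta-chloroperoxybenzoic acid, O=C(OO)c1cccc(Cl)c1
Why: Prilezhaev epoxidation, in which the isolated C1=C10 bond is the only electron-rich alkene (C4=C5 carries two allylic acyloxy groups, C7=C11 is conjugated to the lactone) and the peracid should attack its outer face in the crown conformer that has both ring methyl groups on the face opposite to O6, giving the trans 1R,10R epoxide.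

**Compound list**
1 | (E)-4,4-dimethoxy-2-methylbut-2-enal | O=C/C(C)=C/C(OC)OC | starting material
2 | (2E,4S)-1,1-dimethoxy-3-methylhepta-2,6-dien-4-ol | C=CC[C@H](O)/C(C)=C/C(OC)OC | intermediate
3 | (2E,4S)-4-(tert-butyldimethylsilyloxy)-1,1-dimethoxy-3-methylhepta-2,6-diene | C=CC[C@H](O[Si](C)(C)C(C)(C)C)/C(C)=C/C(OC)OC | intermediate
4 | methacrolein (2-methylprop-2-enal) | C=C(C)C=O | starting material
5 | (2E,5S,6E)-5-(tert-butyldimethylsilyloxy)-8,8-dimethoxy-2,6-dimethylocta-2,6-dienal | O=C/C(C)=C/C[C@H](O[Si](C)(C)C(C)(C)C)/C(C)=C/C(OC)OC | intermediate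
6 | (2E,5S,6E)-5-(tert-butyldimethylsilyloxy)-8,8-dimethoxy-2,6-dimethylocta-2,6-dien-1-ol | OC/C(C)=C/C[C@H](O[Si](C)(C)C(C)(C)C)/C(C)=C/C(OC)OC | intermediate
7 | (2E,4S,6E)-8-bromo-4-(tert-butyldimethylsilyloxy)-1,1-dimethoxy-3,7-dimethylocta-2,6-diene | BrC/C(C)=C/C[C@H](O[Si](C)(C)C(C)(C)C)/C(C)=C/C(OC)OC | intermediate
8 | [(5E,8S,9E)-8-(tert-butyldimethylsilyloxy)-11,11-dimethoxy-5,9-dimethylundeca-5,9-dien-1-yn-1-yl]lithium (lithium acetylide) | [Li]C#CCC/C(C)=C/C[C@H](O[Si](C)(C)C(C)(C)C)/C(C)=C/C(OC)OC | intermediate
9 | (6E,9S,10E)-9-(tert-butyldimethylsilyloxy)-12,12-dimethoxy-6,10-dimethyldodeca-6,10-dien-2-yn-1-ol | OCC#CCC/C(C)=C/C[C@H](O[Si](C)(C)C(C)(C)C)/C(C)=C/C(OC)OC | intermediate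
10 | (2E,4S,6E)-12-bromo-4-(tert-butyldimethylsilyloxy)-1,1-dimethoxy-3,7-dimethyldodeca-2,6-dien-10-yne | BrCC#CCC/C(C)=C/C[C@H](O[Si](C)(C)C(C)(C)C)/C(C)=C/C(OC)OC | intermediate
11 | (2E,4S,6E)-12-bromo-4-(tert-butyldimethylsilyloxy)-3,7-dimethyldodeca-2,6-dien-10-ynal (silyl ether enal) | BrCC#CCC/C(C)=C/C[C@H](O[Si](C)(C)C(C)(C)C)/C(C)=C/C=O | intermediate
12 | (2E,4S,6E)-12-bromo-4-hydroxy-3,7-dimethyldodeca-2,6-dien-10-ynal | BrCC#CCC/C(C)=C/C[C@H](O)/C(C)=C/C=O | intermediate
13 | (2E,4S,6E)-12-bromo-3,7-dimethyl-1-oxododeca-2,6-dien-10-yn-4-yl acetate | BrCC#CCC/C(C)=C/C[C@H](OC(C)=O)/C(C)=C/C=O | intermediate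
14 | (1S,2E,4R,8E)-5-ethenylidene-4-hydroxy-2,8-dimethylcyclodeca-2,8-dien-1-yl acetate | C=C=C1CC/C(C)=C/C[C@H](OC(C)=O)/C(C)=C/[C@H]1O | intermediate
15 | (3S,6R)-3,13-diacetoxygermacra-1(10)E,4E,7(11)-trien-12,6-olide | CC(=O)OCC1=C2CC/C(C)=C/C[C@H](OC(C)=O)/C(C)=C/[C@H]2OC1=O | intermediate
16 | (1R,3S,6R,10R)-3,13-diacetoxy-1,10-epoxygermacra-4E,7(11)-dien-12,6-olide | CC(=O)OCC1=C2CC[C@@]3(C)O[C@@H]3C[C@H](OC(C)=O)/C(C)=C/[C@H]2OC1=O | target

**Step count.** Total: 12 steps. Longest linear sequence: 12 steps (1 → 16).

**Steps most likely to fail**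

Step 11 (the labelled step). The catalyst may be reduced to palladium metal under CO before reoxidation, the allenol may undergo 5-endo oxypalladation to a dihydrofuran, or the π-allyl may lose a β-hydrogen instead of capturing acetate. The fallback uses known chemistry and the same ring-closing bond: from 14, the established chlorocyclocarbonylation of 2,3-allenols (PdCl2 5 mol%, CuCl2 3 equiv, CO 1 atm, THF, rt) should give (3S,6R)-3-acetoxy-13-chlorogermacra-1(10)E,4E,7(11)-trien-12,6-olide F1, with chloride in place of acetate at C13. Displacement of this activated allylic chloride with CsOAc in DMF at room temperature then returns to 15.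

Step 10. Facial selectivity at C6 may be poor if strain in the ten-membered transition state overrides the chiral ligand; oligomerisation at insufficient dilution is a second concern. The fallback replaces reagent control by substrate control and correction. Compound 13 is cyclised with ligand-free CrCl2 in THF at high dilution. If the 6S alcohol, (1S,2E,4S,8E)-5-ethenylidene-4-hydroxy-2,8-dimethylcyclodeca-2,8-dien-1-yl acetate F2, predominates, Mitsunobu esterification with chloroacetic acid (PPh3, DIAD, toluene, 0 °C) should invert C6 to (1S,2E,4R,8E)-4-(chloroacetoxy)-5-ethenylidene-2,8-dimethylcyclodeca-2,8-dien-1-yl acetate F3. Thiourea/NaHCO3 in EtOH should then remove the chloroacetyl group selectively beside the C3 acetate, returning to 14.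

Step 12. Facial selectivity may be poor if the ring populates a second conformer that exposes the other face of C1=C10, and the carboxylic acid by-product may trigger transannular opening of the epoxide. The fallback replaces substrate control by catalyst control: Shi epoxidation of 15 (D-fructose-derived ketone catalyst, KHSO5, K2CO3 buffer, MeCN/dimethoxymethane–water, 0 °C). Its spiro transition state delivers oxygen to E-trisubstituted olefins to give R,R epoxides and should select the matching ring conformer, leading directly to 16 under non-acidic conditions; no new compound is involved.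

**Further compounds**
F1 | step 11 | (3S,6R)-3-acetoxy-13-chlorogermacra-1(10)E,4E,7(11)-trien-12,6-olide | ClCC1=C2CC/C(C)=C/C[C@H](OC(C)=O)/C(C)=C/[C@H]2OC1=O
F2 | step 10 | (1S,2E,4S,8E)-5-ethenylidene-4-hydroxy-2,8-dimethylcyclodeca-2,8-dien-1-yl acetate | C=C=C1CC/C(C)=C/C[C@H](OC(C)=O)/C(C)=C/[C@@H]1O
F3 | step 10 | (1S,2E,4R,8E)-4-(chloroacetoxy)-5-ethenylidene-2,8-dimethylcyclodeca-2,8-dien-1-yl acetate | C=C=C1CC/C(C)=C/C[C@H](OC(C)=O)/C(C)=C/[C@H]1OC(=O)CCl
F0 | step 12 | none | none
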